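**Retrosynthetic overview**

- Target 13 is a depside. Ring A (numbered as a benzoate: C1 carboxyl, C2 OH, C3 CHO, C4 OH, C5 OH, C6 CH3) is cut back by C3 deformylation and C4 O-benzylation to hydroquinone 10.
- The strategy rests on the oxygen pattern of ring A: hydroxyls para to each other at C2 and C5 plus a third oxygen at C4. This is the pattern left by a 2-siloxy-4-alkoxyfuran cycloadduct once its oxygen bridge has opened, while C1 (carboxyl) and C6 (methyl) are the two carbons of a but-2-ynoate.
- Key disconnection: the C1–C2 and C5–C6 bonds of ring A, a (4+2) cycloaddition of siloxyfuran 3 with aryl but-2-ynoate 7. The ester of 7 is already the depside link to ring B, so the crowded 2,6-disubstituted benzoate is never acylated.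
- Furan 3 comes from tetronic acid 1 (O-benzylation, silylation). Ynoate 7 comes from methyl 2,4-dihydroxy-3,6-dimethylbenzoate 4 and but-2-ynoic acid 5 (4-O-acylation, 2-O-silylation).
- Ring order: ring B is bought; ring A is the only ring formed (step 5), then formylated and debenzylated.

Key step: step 5

Remark: the chelated ring B phenol is carried through the cycloaddition as a tert-butyldimethylsilyl ether, installed with a non-nucleophilic base so that the base-labile aryl ynoate never meets a phenoxide, and it is shed together with the ring A silyl group in the fluoride work-up; all isolated compounds are achiral and cycloadduct 8 is racemic.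

**Step 1**
Reactants: 1 tetronic acid (4-hydroxyfuran-2(5H)-one)
Product: 2 4-(benzyloxy)furan-2(5H)-one
Conditions: BnOH, PPh3, DIAD, THF, 0 °C → rt
Reagents that add atoms: benzyl alcohol, OCc1ccccc1
Why: Mitsunobu O-alkylation of the vinylogous carboxylic acid, which is acidic enough to protonate the betaine and is alkylated at the enol oxygen, avoiding the C-benzylation that a benzyl halide and base give with tetronic acid.

**Step 2**
Reactants: 2 4-(benzyloxy)furan-2(5H)-one
Product: 3 4-(benzyloxy)-2-[(tert-butyldimethylsilyl)oxy]furan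
Conditions: TBSOTf, Et3N, CH2Cl2, 0 °C; pentane extraction, used without chromatography
Reagents that add atoms: tert-butyldimethylsilyl trifluoromethanesulfonate, CC(C)(C)[Si](C)(C)OS(=O)(=O)C(F)(F)F
Why: Silylation of the lactone carbonyl followed by loss of a C5 proton to the amine (soft enolization) converts the butenolide into the aromatic 2-siloxyfuran, the standard preparation of silyloxyfurans.

**Step 3**
Reactants: 4 methyl 2,4-dihydroxy-3,6-dimethylbenzoate; 5 but-2-ynoic acid
Product: 6 methyl 4-(but-2-ynoyloxy)-2-hydroxy-3,6-dimethylbenzoate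
Conditions: DCC, DMAP (cat.), CH2Cl2, 0 °C → rt
Reagents that add atoms: none
Why: Steglich esterification, selective for the 4-hydroxyl because the 2-hydroxyl is locked in a hydrogen bond to the ester carbonyl and is flanked by the ester and the 3-methyl group.

**Step 4**
Reactants: 6 methyl 4-(but-2-ynoyloxy)-2-hydroxy-3,6-dimethylbenzoate
Product: 7 methyl 4-(but-2-ynoyloxy)-2-[(tert-butyldimethylsilyl)oxy]-3,6-dimethylbenzoate
Conditions: TBSOTf, 2,6-lutidine, CH2Cl2, 0 °C → rt
Reagents that add atoms: tert-butyldimethylsilyl trifluoromethanesulfonate, CC(C)(C)[Si](C)(C)OS(=O)(=O)C(F)(F)F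
Why: O-silylation with a silyl triflate, which is electrophilic enough to cap the hindered, chelated phenol, while the hindered pyridine base neither adds to the ynoate nor generates a phenoxide that could cleave the aryl ester.

**Step 5**
Reactants: 3 4-(benzyloxy)-2-[(tert-butyldimethylsilyl)oxy]furan; 7 methyl 4-(but-2-ynoyloxy)-2-[(tert-butyldimethylsilyl)oxy]-3,6-dimethylbenzoate
Product: 10 methyl 4-{[4-(benzyloxy)-2,5-dihydroxy-6-methylbenzoyl]oxy}-2-hydroxy-3,6-dimethylbenzoate, via oxabicyclic cycloadduct 8 (not isolated), via bis-silyl ether 9 (not isolated)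
Conditions: 3 (excess), toluene, 110 °C, sealed tube, argon; then Bu4NF, AcOH, THF, 0 °C
Reagents that add atoms: none
Why: The electron-rich furan 3, a cyclic vinylogous silyl ketene acetal, adds as the diene to the electron-poor aryl ynoate 7 in a thermal normal-demand (4+2) cycloaddition, furan C5 bonding to the methyl-bearing beta carbon (C5–C6 of ring A) and furan C2 to the alpha carbon (C1–C2), probably asynchronously with the C5–C6 bond leading. The closest known reaction is the Diels–Alder benzannulation of 2-silyloxyfurans with acetylenic esters, which gives para-silyloxyphenols after opening of the oxygen bridge. Ring A, the only ring formed, is a six-membered carbocycle closed by this intermolecular cycloaddition; in adduct 8 the bridge C–O bond at the silyloxy bridgehead then ionizes (the cation is stabilized by the silyloxy oxygen and, through the enol ether, by the benzyloxy group) and loss of the other bridgehead proton aromatizes to 9, so the bridge oxygen becomes the C5 hydroxyl and the silyloxy oxygen the C2 oxygen. No stereocenter survives, so only regiochemistry must be controlled: the largest donor coefficient of 3 lies at unsubstituted C5, reinforced by both the 2-silyloxy and the 4-benzyloxy group, and the largest acceptor coefficient of 7 lies at the beta carbon, which places the benzyloxy group at C4 and not at C3. The aryl ester makes the alkyne more electron-poor than in an alkyl but-2-ynoate and the excess of 3 compensates for the slow reaction of the beta-methyl ynoate; no Lewis acid is used, since it could trigger hydroarylation of the aryl ynoate onto ring B. Acetic acid-buffered Bu4NF finally removes both silyl groups without exposing the hydroquinone or the depside ester to free base.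

**Step 6**
Reactants: 10 methyl 4-{[4-(benzyloxy)-2,5-dihydroxy-6-methylbenzoyl]oxy}-2-hydroxy-3,6-dimethylbenzoate
Product: 12 methyl 4-{[4-(benzyloxy)-3-formyl-2,5-dihydroxy-6-methylbenzoyl]oxy}-2-hydroxy-3,6-dimethylbenzoate, via hydroxymethyl intermediate 11 (not isolated)
Conditions: MgCl2, Et3N, (CH2O)n, THF, reflux, argon; then 1 M HCl
Reagents that add atoms: paraformaldehyde (as formaldehyde), C=O
Why: Casnati–Skattebøl magnesium-mediated ortho-formylation, in which the magnesium phenoxide at C2–O delivers formaldehyde to C3, the only unsubstituted ring A carbon, and the resulting hydroxymethyl compound 11 is oxidized by a second formaldehyde, while ring B has no free position ortho to its phenol and the method does not attack para positions.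

**Step 7**
Reactants: 12 methyl 4-{[4-(benzyloxy)-3-formyl-2,5-dihydroxy-6-methylbenzoyl]oxy}-2-hydroxy-3,6-dimethylbenzoate
Product: 13 methyl 4-[(3-formyl-2,4,5-trihydroxy-6-methylbenzoyl)oxy]-2-hydroxy-3,6-dimethylbenzoate (CNP0216802.0)
Conditions: BCl3, C6HMe5, CH2Cl2, −78 → −20 °C; then H2O
Reagents that add atoms: none
Why: Lewis-acid cleavage of the aryl benzyl ether, assisted by chelation of boron between the ether oxygen and the neighbouring formyl group, with pentamethylbenzene trapping the benzyl cation so that ring B is not C-benzylated and with both esters and the aldehyde expected to survive at low temperature.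

**Compound list**

1 | tetronic acid (4-hydroxyfuran-2(5H)-one) | O=C1C=C(O)CO1 | starting material
2 | 4-(benzyloxy)furan-2(5H)-one | O=C1C=C(OCc2ccccc2)CO1 | intermediate
3 | 4-(benzyloxy)-2-[(tert-butyldimethylsilyl)oxy]furan | CC(C)(C)[Si](C)(C)Oc1cc(OCc2ccccc2)co1 | intermediate
4 | methyl 2,4-dihydroxy-3,6-dimethylbenzoate | COC(=O)c1c(C)cc(O)c(C)c1O | starting material
5 | but-2-ynoic acid | CC#CC(=O)O | starting material
6 | methyl 4-(but-2-ynoyloxy)-2-hydroxy-3,6-dimethylbenzoate | CC#CC(=O)Oc1cc(C)c(C(=O)OC)c(O)c1C | intermediate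
7 | methyl 4-(but-2-ynoyloxy)-2-[(tert-butyldimethylsilyl)oxy]-3,6-dimethylbenzoate | CC#CC(=O)Oc1cc(C)c(C(=O)OC)c(O[Si](C)(C)C(C)(C)C)c1C | intermediate
8 | 4-(methoxycarbonyl)-2,5-dimethyl-3-[(tert-butyldimethylsilyl)oxy]phenyl 5-(benzyloxy)-1-[(tert-butyldimethylsilyl)oxy]-3-methyl-7-oxabicyclo[2.2.1]hepta-2,5-diene-2-carboxylate (racemic; the two bridgehead centres are tied together by the bicycle) | CC1=C(C(=O)Oc3cc(C)c(C(=O)OC)c(O[Si](C)(C)C(C)(C)C)c3C)C2(O[Si](C)(C)C(C)(C)C)C=C(OCc4ccccc4)C1O2 | intermediate
9 | methyl 4-({4-(benzyloxy)-2-[(tert-butyldimethylsilyl)oxy]-5-hydroxy-6-methylbenzoyl}oxy)-2-[(tert-butyldimethylsilyl)oxy]-3,6-dimethylbenzoate | COC(=O)c1c(C)cc(OC(=O)c2c(C)c(O)c(OCc3ccccc3)cc2O[Si](C)(C)C(C)(C)C)c(C)c1O[Si](C)(C)C(C)(C)C | intermediate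
10 | methyl 4-{[4-(benzyloxy)-2,5-dihydroxy-6-methylbenzoyl]oxy}-2-hydroxy-3,6-dimethylbenzoate | COC(=O)c1c(C)cc(OC(=O)c2c(C)c(O)c(OCc3ccccc3)cc2O)c(C)c1O | intermediate
11 | methyl 4-{[4-(benzyloxy)-2,5-dihydroxy-3-(hydroxymethyl)-6-methylbenzoyl]oxy}-2-hydroxy-3,6-dimethylbenzoate | COC(=O)c1c(C)cc(OC(=O)c2c(C)c(O)c(OCc3ccccc3)c(CO)c2O)c(C)c1O | intermediate
12 | methyl 4-{[4-(benzyloxy)-3-formyl-2,5-dihydroxy-6-methylbenzoyl]oxy}-2-hydroxy-3,6-dimethylbenzoate | COC(=O)c1c(C)cc(OC(=O)c2c(C)c(O)c(OCc3ccccc3)c(C=O)c2O)c(C)c1O | intermediate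
13 | methyl 4-[(3-formyl-2,4,5-trihydroxy-6-methylbenzoyl)oxy]-2-hydroxy-3,6-dimethylbenzoate | COC(=O)c1c(C)cc(OC(=O)c2c(C)c(O)c(O)c(C=O)c2O)c(C)c1O | target

**Step count**

Total: 7 steps. Longest linear sequence: 5 steps (4 → 6 → 7 → 10 → 12 → 13, or equally 1 → 2 → 3 → 10 → 12 → 13).

**Steps most likely to fail**

Step 5. The beta-methyl ynoate is a slow dienophile, so thermal decomposition or protodesilylation of the siloxyfuran may outrun the cycloaddition, or the reaction may stop at an open-chain conjugate adduct. The fallback replaces the alkyne by its more reactive allene isomer; it sets out from 4 (furan 3 is used unchanged) and comes back at 10. Esterification of 4 with but-3-ynoic acid under Mukaiyama conditions (2-chloro-1-methylpyridinium iodide, Et3N, CH2Cl2) is expected to give, with isomerization in the flask, methyl 4-(buta-2,3-dienoyloxy)-2-hydroxy-3,6-dimethylbenzoate F1. Silylation as in step 4 should give methyl 4-(buta-2,3-dienoyloxy)-2-[(tert-butyldimethylsilyl)oxy]-3,6-dimethylbenzoate F2. Cycloaddition of 3 across the activated alpha,beta double bond of F2 (toluene, 60–80 °C), with furan C5 again bonding to the electrophilic central allene carbon, should give 4-(methoxycarbonyl)-2,5-dimethyl-3-[(tert-butyldimethylsilyl)oxy]phenyl 5-(benzyloxy)-1-[(tert-butyldimethylsilyl)oxy]-3-methylidene-7-oxabicyclo[2.2.1]hept-5-ene-2-carboxylate F3. Buffered Bu4NF then opens the bridge, and the exocyclic methylene tautomerizes into the ring as the C6 methyl, giving 10.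

Step 6. The only directing phenoxide is chelated to the depside carbonyl, so ortho-attack may be slow; hydroxymethylation could stall, or the hydroquinone could be oxidized under the basic conditions. The fallback changes the order of the endgame; it sets out from 10 and comes back at 13, bypassing 12 and step 7. Hydrogenolysis of 10 (H2, Pd on carbon (Pd/C), EtOAc, rt) should give methyl 2-hydroxy-3,6-dimethyl-4-[(2,4,5-trihydroxy-6-methylbenzoyl)oxy]benzoate F4. In F4 the C3 carbon lies between two free hydroxyls and is far more nucleophilic. Formylation under argon (MgCl2, Et3N, (CH2O)n, THF, reflux) should then pass through methyl 2-hydroxy-3,6-dimethyl-4-{[2,4,5-trihydroxy-3-(hydroxymethyl)-6-methylbenzoyl]oxy}benzoate F5 and give 13 directly.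

Step 7. The Lewis acid may cleave the depside or the methyl ester, or the product may be released incompletely from its boron chelates. The fallback replaces Lewis-acid dealkylation by catalytic hydrogenolysis; it sets out from 12 and comes back at 13 and makes no new compound (F0). Brief exposure to H2 (1 atm) over Pd on carbon (Pd/C) in EtOAc at rt, stopped when 12 is consumed, should remove the benzyl group, and the hydrogen-bonded aldehyde is expected to survive.

**Further compounds**

F1 | step 5 | methyl 4-(buta-2,3-dienoyloxy)-2-hydroxy-3,6-dimethylbenzoate | C=C=CC(=O)Oc1cc(C)c(C(=O)OC)c(O)c1C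
F2 | step 5 | methyl 4-(buta-2,3-dienoyloxy)-2-[(tert-butyldimethylsilyl)oxy]-3,6-dimethylbenzoate | C=C=CC(=O)Oc1cc(C)c(C(=O)OC)c(O[Si](C)(C)C(C)(C)C)c1C
F3 | step 5 | 4-(methoxycarbonyl)-2,5-dimethyl-3-[(tert-butyldimethylsilyl)oxy]phenyl 5-(benzyloxy)-1-[(tert-butyldimethylsilyl)oxy]-3-methylidene-7-oxabicyclo[2.2.1]hept-5-ene-2-carboxylate (mixture of racemic diastereomers) | C=C1C(C(=O)Oc3cc(C)c(C(=O)OC)c(O[Si](C)(C)C(C)(C)C)c3C)C2(O[Si](C)(C)C(C)(C)C)C=C(OCc4ccccc4)C1O2
F4 | step 6 | methyl 2-hydroxy-3,6-dimethyl-4-[(2,4,5-trihydroxy-6-methylbenzoyl)oxy]benzoate | COC(=O)c1c(C)cc(OC(=O)c2c(C)c(O)c(O)cc2O)c(C)c1O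
F5 | step 6 | methyl 2-hydroxy-3,6-dimethyl-4-{[2,4,5-trihydroxy-3-(hydroxymethyl)-6-methylbenzoyl]oxy}benzoate | COC(=O)c1c(C)cc(OC(=O)c2c(C)c(O)c(O)c(CO)c2O)c(C)c1O
F0 | step 7 | none | none
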